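**Retrosynthetic overview**
1. Target 10 comes from flavone-5,8-quinone 9 by reduction; 9 comes from acylquinone 8 by cutting O1–C8a, where the enol oxygen replaces the C8a methoxy group.
2. 8 comes from diketone 7 by oxidative demethylation of the para methoxy pair that becomes C5 and C8; 7 comes from ketone 4 and acid chloride 5 (C2–C3 bond); 4 comes from arene 1 and amide 2 (C4–C4a bond).
3. Ring order: rings A and B are bought as benzene rings, ring A is raised to the quinone, and ring C (the pyranone) is the only ring closed.
4. Feature: the O1–C8a bond lies next to C8 of the para C5/C8 oxygen pair of ring A. At the 5,8-quinone level C8a carries a methoxy group and is β to both the C5 and the C4 carbonyl, so a tethered enol oxygen can displace that methoxy group; the quinone oxygens are already the C5 and C8 hydroxyls of the target.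

Key step: step 4

Remark: flavone numbering (O1 to C8a) is used for 8–10. Compounds 7 and 8 are racemic at the methoxy-bearing carbon between the two carbonyls; this centre is enolisable and becomes sp2 C3 in step 4, so it is not controlled.

**Step 1**
Reactants: 1 1,2,3,5-tetramethoxybenzene; 2 N,2-dimethoxy-N-methylacetamide
Product: 4 2-methoxy-1-(2,3,4,6-tetramethoxyphenyl)ethan-1-one, via (2,3,4,6-tetramethoxyphenyl)lithium 3 (not isolated)
Conditions: n-BuLi (1.05 equiv), THF, 0 °C; then 2, −78 °C to 0 °C; 1 M HCl
Reagents that add atoms: none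
Why: Directed ortho-lithiation followed by Weinreb ketone synthesis: the two ring hydrogens of 1 are equivalent and each lies between two methoxy groups, so a single aryllithium should form, and its addition to the Weinreb amide stops at the ketone through the chelated tetrahedral intermediate.

**Step 2**
Reactants: 4 2-methoxy-1-(2,3,4,6-tetramethoxyphenyl)ethan-1-one; 5 2,3,4-trimethoxybenzoyl chloride
Product: 7 2-methoxy-1-(2,3,4,6-tetramethoxyphenyl)-3-(2,3,4-trimethoxyphenyl)propane-1,3-dione (racemic), via lithium (Z)-2-methoxy-1-(2,3,4,6-tetramethoxyphenyl)ethen-1-olate 6 (not isolated)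
Conditions: LiN(SiMe3)2 (2.2 equiv), THF, −78 °C; then 5, −78 °C to 0 °C; 1 M HCl
Reagents that add atoms: none
Why: Crossed Claisen-type C-aroylation of a chelated lithium enolate by an aroyl chloride, in which the second equivalent of base stores the acidic product as its lithium diketonate and so prevents a second acylation; the new stereocentre is formed racemic and needs no control.

**Step 3**
Reactants: 7 2-methoxy-1-(2,3,4,6-tetramethoxyphenyl)-3-(2,3,4-trimethoxyphenyl)propane-1,3-dione
Product: 8 3,5-dimethoxy-2-[2-methoxy-3-oxo-3-(2,3,4-trimethoxyphenyl)propanoyl]cyclohexa-2,5-diene-1,4-dione (racemic)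
Conditions: (NH4)2Ce(NO3)6 (2.5 equiv), MeCN/H2O, 0 °C, short contact time; cold extractive work-up, crude product used at once
Reagents that add atoms: water, O
Why: Oxidative demethylation of a para-dimethoxyarene by tetravalent cerium: ring A is the more electron-rich ring and holds the only para methoxy pair (the future C5 and C8), so oxidation with capture of water at these two carbons and loss of two molecules of methanol should give the 1,4-quinone and leave ring B untouched.

**Step 4**
Reactants: 8 3,5-dimethoxy-2-[2-methoxy-3-oxo-3-(2,3,4-trimethoxyphenyl)propanoyl]cyclohexa-2,5-diene-1,4-dione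
Product: 9 3,7-dimethoxy-2-(2,3,4-trimethoxyphenyl)-4H-chromene-4,5,8-trione
Conditions: CsOAc (1 equiv), 4 Å molecular sieves, MeCN (0.01 M), 0 °C to rt, argon, dark
Reagents that add atoms: none
Why: Acetate reversibly forms the cesium enolate of the 2-methoxy-1,3-diketone, whose oxygen on the aryl-bearing carbon adds to C8a, a carbon β to both the C5 quinone carbonyl and the C4 side-chain carbonyl, and the stabilised adduct then expels methoxide from C8a to restore the C4a=C8a double bond, the methoxide being protonated by acetic acid so that the base is returned. The closest known reactions are the exchange of methoxy groups on methoxy-1,4-benzoquinones by alkoxides, phenoxides and amines, and the base-mediated closure of 1-(2-fluoroaryl)-1,3-diketones to chromones. Ring C closes in a 6-endo-trig mode, since the attacked C8a and its double-bond partner C4a both lie in the new six-membered ring. No stereocentre is formed, and the labile centre of 8 becomes sp2 C3. The step needs attack through oxygen and not carbon, at C8a and not at C7 or C6, and within one molecule: attack through carbon would need a four-membered ring, the C7 methoxy group and C6–H are out of reach of the tether and lack the acyl activation, and high dilution suppresses intermolecular addition. The large cesium ion chelates weakly, so the enolate can leave the U-shaped chelate and turn its oxygen toward C8a.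

**Step 5**
Reactants: 9 3,7-dimethoxy-2-(2,3,4-trimethoxyphenyl)-4H-chromene-4,5,8-trione
Product: 10 5,8-dihydroxy-3,7-dimethoxy-2-(2,3,4-trimethoxyphenyl)-4H-chromen-4-one (5,8-dihydroxy-3,7,2',3',4'-pentamethoxyflavone)
Conditions: Na2S2O4 (excess), EtOAc/H2O, rt, argon; wash with dilute HCl
Reagents that add atoms: none
Why: Two-electron reduction of a quinone to its hydroquinone by dithionite, which turns the C5 and C8 carbonyls into the two hydroxyls and should touch neither the pyranone nor the methyl ethers.

**Compound list**
1 | 1,2,3,5-tetramethoxybenzene | COc1cc(OC)c(OC)c(OC)c1 | starting material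
2 | N,2-dimethoxy-N-methylacetamide | COCC(=O)N(C)OC | starting material
3 | (2,3,4,6-tetramethoxyphenyl)lithium | [Li]c1c(OC)cc(OC)c(OC)c1OC | intermediate
4 | 2-methoxy-1-(2,3,4,6-tetramethoxyphenyl)ethan-1-one | COCC(=O)c1c(OC)cc(OC)c(OC)c1OC | intermediate
5 | 2,3,4-trimethoxybenzoyl chloride | COc1ccc(C(Cl)=O)c(OC)c1OC | starting material
6 | lithium (Z)-2-methoxy-1-(2,3,4,6-tetramethoxyphenyl)ethen-1-olate | CO/C=C(\O[Li])c1c(OC)cc(OC)c(OC)c1OC | intermediate
7 | 2-methoxy-1-(2,3,4,6-tetramethoxyphenyl)-3-(2,3,4-trimethoxyphenyl)propane-1,3-dione (racemic) | COc1ccc(C(=O)C(OC)C(=O)c2c(OC)cc(OC)c(OC)c2OC)c(OC)c1OC | intermediate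
8 | 3,5-dimethoxy-2-[2-methoxy-3-oxo-3-(2,3,4-trimethoxyphenyl)propanoyl]cyclohexa-2,5-diene-1,4-dione (racemic) | COC1=CC(=O)C(C(=O)C(OC)C(=O)c2ccc(OC)c(OC)c2OC)=C(OC)C1=O | intermediate
9 | 3,7-dimethoxy-2-(2,3,4-trimethoxyphenyl)-4H-chromene-4,5,8-trione | COC1=CC(=O)C2=C(OC(-c3ccc(OC)c(OC)c3OC)=C(OC)C2=O)C1=O | intermediate
10 | 5,8-dihydroxy-3,7-dimethoxy-2-(2,3,4-trimethoxyphenyl)-4H-chromen-4-one | COc1ccc(-c2oc3c(O)c(OC)cc(O)c3c(=O)c2OC)c(OC)c1OC | target

**Step count and risks**
Total steps: 5. Longest linear sequence: 5 (1 → 4 → 7 → 8 → 9 → 10).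

Steps most likely to fail:

1. Step 4. The enolate may add through carbon to C6 of a second quinone molecule, transfer an electron to the quinone, or rest as the reversible hemiketal at the C5 carbonyl; the activated C8a methoxy group may also be lost to adventitious water before the ring closes. The fallback sets out from ketone 4 and returns at quinone 9; it builds the pyranone in the classical way and makes the quinone afterwards. Ketone 4 would be treated with AlCl3 in MeCN, which should cleave the methoxy group crowded between the acyl group and a second methoxy group, as polymethoxyacetophenones generally behave, to give 1-(2-hydroxy-3,4,6-trimethoxyphenyl)-2-methoxyethan-1-one F1. Its dianion (LiN(SiMe3)2, THF, −78 °C) would be C-aroylated with 5 to give 1-(2-hydroxy-3,4,6-trimethoxyphenyl)-2-methoxy-3-(2,3,4-trimethoxyphenyl)propane-1,3-dione F2. Cyclodehydration (H2SO4 in AcOH) would give 3,5,7,8-tetramethoxy-2-(2,3,4-trimethoxyphenyl)-4H-chromen-4-one F3. Oxidative demethylation of its C5/C8 methoxy pair with (NH4)2Ce(NO3)6 in aqueous MeCN (or with aqueous HNO3) would then give 9.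

2. Step 3. Tetravalent cerium may also oxidise the enol of the 1,3-diketone or ring B, an ortho-quinone may form, and the acidic aqueous medium may hydrolyse the activated methoxy group of the new quinone. The fallback sets out from ketone 4 and returns at quinone 8; it moves the cerium oxidation to a stage without a diketone or a second ring, so that the last oxidation is of a hydroquinone. Ketone 4 would be oxidised with (NH4)2Ce(NO3)6 to 3,5-dimethoxy-2-(methoxyacetyl)cyclohexa-2,5-diene-1,4-dione F4 and reduced with Na2S2O4 to 1-(3,6-dihydroxy-2,4-dimethoxyphenyl)-2-methoxyethan-1-one F5. Its trianion (LiN(SiMe3)2, 4.3 equiv, THF, −78 °C) would be C-aroylated with 5 to give 1-(3,6-dihydroxy-2,4-dimethoxyphenyl)-2-methoxy-3-(2,3,4-trimethoxyphenyl)propane-1,3-dione F6 after a buffered work-up. This hydroquinone would be oxidised under neutral conditions with Ag2O (MgSO4, Et2O) to 8. It must be kept away from acid so that its hydroxyl ortho to the ketone does not close the isomeric 5,6,7-oxygenated flavone.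

3. Step 2. The enolate may be acylated on oxygen to an enol ester, or the product may be acylated a second time. The fallback sets out from ketone 4 (through enolate 6) and returns at diketone 7; it makes the carbon–carbon bond by an aldol addition, where attack through oxygen leads nowhere. Enolate 6 would be added to 2,3,4-trimethoxybenzaldehyde F7 (THF, −78 °C) to give 3-hydroxy-2-methoxy-1-(2,3,4,6-tetramethoxyphenyl)-3-(2,3,4-trimethoxyphenyl)propan-1-one F8 as a mixture of racemic diastereomers. Oxidation of the secondary alcohol with Dess–Martin periodinane (CH2Cl2, NaHCO3) would give 7.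

**Further compounds**
F1 | step 4 | 1-(2-hydroxy-3,4,6-trimethoxyphenyl)-2-methoxyethan-1-one | COCC(=O)c1c(O)c(OC)c(OC)cc1OC
F2 | step 4 | 1-(2-hydroxy-3,4,6-trimethoxyphenyl)-2-methoxy-3-(2,3,4-trimethoxyphenyl)propane-1,3-dione (racemic) | COc1ccc(C(=O)C(OC)C(=O)c2c(O)c(OC)c(OC)cc2OC)c(OC)c1OC
F3 | step 4 | 3,5,7,8-tetramethoxy-2-(2,3,4-trimethoxyphenyl)-4H-chromen-4-one | COc1ccc(-c2oc3c(OC)c(OC)cc(OC)c3c(=O)c2OC)c(OC)c1OC
F4 | step 3 | 3,5-dimethoxy-2-(methoxyacetyl)cyclohexa-2,5-diene-1,4-dione | COCC(=O)C1=C(OC)C(=O)C(OC)=CC1=O
F5 | step 3 | 1-(3,6-dihydroxy-2,4-dimethoxyphenyl)-2-methoxyethan-1-one | COCC(=O)c1c(OC)c(O)c(OC)cc1O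
F6 | step 3 | 1-(3,6-dihydroxy-2,4-dimethoxyphenyl)-2-methoxy-3-(2,3,4-trimethoxyphenyl)propane-1,3-dione (racemic) | COc1ccc(C(=O)C(OC)C(=O)c2c(OC)c(O)c(OC)cc2O)c(OC)c1OC
F7 | step 2 | 2,3,4-trimethoxybenzaldehyde | COc1ccc(C=O)c(OC)c1OC
F8 | step 2 | 3-hydroxy-2-methoxy-1-(2,3,4,6-tetramethoxyphenyl)-3-(2,3,4-trimethoxyphenyl)propan-1-one (mixture of racemic diastereomers) | COc1ccc(C(O)C(OC)C(=O)c2c(OC)cc(OC)c(OC)c2OC)c(OC)c1OC
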